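**Retrosynthetic overview**
1. Locants (briarane): C1 quaternary fusion carbon (CH3 = C15), C2 CH–OAc, C3/C4 CH2, C5(CH3)=C6 Z-olefin, C7 lactone O–CH, C8 C–OH, C9 CH–OAc, C10 fusion CH, C11 CH(CH3), C12 CH–OH, C13=C14, C17 lactone CH(CH3), C19 lactone C=O.
2. Enabling feature: in the cyclohexene ring (C1, C10–C14) the quaternary C1 stands para to the oxygenated C12, so this ring is a desymmetrised 4,4-disubstituted cyclohexa-2,5-dienone. O–C9 and O–C12 are 1,4-related, so C9–C10 is the bond an α-oxy C9 radical makes with the enone β-carbon C10.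
3. 26 <= OH-directed hydrogenation of C11=CH2 <= Evans–Tishchenko transfer (C9–OH to C9–OAc, C12=O to C12–OH) <= α'-methylenation <= tricyclic enone 22.
4. 22 <= C9–C10 closure of dienone diol 21, whose six-membered ring is still achiral. 21 <= C7–C8 aldol/lactonisation of dioxolanone acid 17 (Evans aldol, C8–C17) with (Z)-enal 12 (C3–C4 enolate alkylation, CBS reduction at C2).
5. Ring order: six-membered carbocycle (Birch reductive methylation of acetophenone, step 1), γ-lactone (step 13), ten-membered carbocycle (step 16).

Key step: step 16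

Remark on the chemistry: β denotes the face of the six-membered ring that carries the C15 methyl. Compound 22 may rest partly as its C9–O–C12 hemiketal, which is assumed to equilibrate with the open hydroxy enone that is written.

**Step 1**
Reactants: 1 acetophenone
Product: 2 1-(1-methylcyclohexa-2,5-dien-1-yl)ethan-1-one
Conditions: K, t-BuOH (1 equiv), NH3(l)/THF, −78 °C; LiBr; MeI, −78 °C
Reagents that add atoms: methyl iodide CI
Why: Birch reductive alkylation of an aryl ketone, in which the dienolate from two-electron reduction and para protonation is methylated at the ipso carbon, so the cheap arene is dearomatised and quaternary C1 is installed on a mirror plane (no stereocentre yet).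

**Step 2**
Reactants: 3 (tert-butyldimethylsilyloxy)acetaldehyde; 4 ethyl 2-[bis(2,2,2-trifluoroethoxy)phosphoryl]propanoate
Product: 5 ethyl (2Z)-4-[(tert-butyldimethylsilyl)oxy]-2-methylbut-2-enoate
Conditions: KHMDS, 18-crown-6, THF, −78 °C
Reagents that add atoms: none
Why: Still–Gennari olefination, in which the electron-poor phosphonate with a dissociated potassium base eliminates under kinetic control and should give the (Z)-trisubstituted enoate, with C4 and C7 cis on C5=C6.

**Step 3**
Reactants: 5 (Z)-enoate
Product: 6 (2Z)-4-[(tert-butyldimethylsilyl)oxy]-2-methylbut-2-en-1-ol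
Conditions: DIBAL-H (2.2 equiv), CH2Cl2, −78 °C; Rochelle salt
Reagents that add atoms: none
Why: DIBAL-H 1,2-reduction of the enoate to the allylic alcohol leaves the silyl ether and the olefin geometry untouched.

**Step 4**
Reactants: 6 (Z)-allylic alcohol
Product: 7 {[(2Z)-4-bromo-3-methylbut-2-en-1-yl]oxy}(tert-butyl)dimethylsilane
Conditions: CBr4, PPh3, CH2Cl2, 0 °C
Reagents that add atoms: carbon tetrabromide BrC(Br)(Br)Br
Why: Appel bromination displaces the oxyphosphonium ion by SN2 under neutral conditions, so the (Z)-allylic system should neither transpose nor isomerise.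

**Step 5**
Reactants: 2 methyl ketone; 7 (Z)-allylic bromide
Product: 8 (4Z)-6-[(tert-butyldimethylsilyl)oxy]-4-methyl-1-(1-methylcyclohexa-2,5-dien-1-yl)hex-4-en-1-one
Conditions: LDA, THF, −78 °C; 7, DMPU, −78 to −20 °C
Reagents that add atoms: none
Why: Kinetic lithium enolate alkylation, in which 2 has a single enolisable position (the acetyl CH3 = C3) and the primary allylic bromide reacts by SN2 to forge C3–C4.

**Step 6**
Reactants: 8 ketone
Product: 9 (1R,4Z)-6-[(tert-butyldimethylsilyl)oxy]-4-methyl-1-(1-methylcyclohexa-2,5-dien-1-yl)hex-4-en-1-ol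
Conditions: (S)-Me-CBS (20 mol %), catecholborane, toluene, −78 °C
Reagents that add atoms: none
Why: Corey–Bakshi–Shibata reduction, in which the quaternary dienyl carbon is the large and the CH2 chain the small ketone substituent, so the (S)-oxazaborolidine should give the (R)-carbinol at C2, and catecholborane at low temperature does not hydroborate the olefins.

**Step 7**
Reactants: 9 alcohol
Product: 10 (1R,4Z)-6-[(tert-butyldimethylsilyl)oxy]-4-methyl-1-(1-methylcyclohexa-2,5-dien-1-yl)hex-4-en-1-yl acetate
Conditions: Ac2O, pyridine, DMAP (cat.), CH2Cl2, rt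
Reagents that add atoms: acetic anhydride CC(=O)OC(C)=O
Why: DMAP-catalysed acylation installs the final C2 acetate, which also protects this oxygen for the rest of the route.

**Step 8**
Reactants: 10 silyl ether
Product: 11 (1R,4Z)-6-hydroxy-4-methyl-1-(1-methylcyclohexa-2,5-dien-1-yl)hex-4-en-1-yl acetate
Conditions: HF·pyridine, THF, 0 °C
Reagents that add atoms: none
Why: Fluoride-induced desilylation in a buffered acidic medium frees the primary allylic alcohol without touching the acetate.

**Step 9**
Reactants: 11 allylic alcohol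
Product: 12 (1R,4Z)-4-methyl-1-(1-methylcyclohexa-2,5-dien-1-yl)-6-oxohex-4-en-1-yl acetate
Conditions: activated MnO2, CH2Cl2, rt
Reagents that add atoms: none
Why: Manganese dioxide oxidises only the allylic alcohol and, being neutral and heterogeneous, should preserve the (Z)-geometry of the enal.

**Step 10**
Reactants: 13 (4R)-4-benzyl-3-propanoyl-1,3-oxazolidin-2-one; 14 ethyl glyoxylate
Product: 15 ethyl (2R,3R)-4-[(4R)-4-benzyl-2-oxo-1,3-oxazolidin-3-yl]-2-hydroxy-3-methyl-4-oxobutanoate
Conditions: Bu2BOTf, Et3N, CH2Cl2, 0 °C; 14, −78 to 0 °C; MeOH, pH 7 buffer, H2O2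
Reagents that add atoms: none
Why: Evans syn-aldol reaction, in which the (Z)-boron enolate reacts through a Zimmerman–Traxler chair on the face opposite the benzyl group and so sets C17 (R) and the C8 carbinol (R) in the syn relationship.

**Step 11**
Reactants: 15 aldol imide
Product: 16 (2R,3R)-2-hydroxy-3-methylbutanedioic acid
Conditions: LiOH, H2O2, THF/H2O, 0 °C to rt; Na2SO3; HCl
Reagents that add atoms: hydrogen peroxide OO; lithium hydroxide [Li+].[OH-]
Why: Hydroperoxide cleaves the imide at the exocyclic carbonyl and excess hydroxide saponifies the ethyl ester, mild conditions that should not epimerise C17 or trigger retro-aldol cleavage.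

**Step 12**
Reactants: 16 diacid
Product: 17 (2R)-2-[(2R,4R)-2-tert-butyl-5-oxo-1,3-dioxolan-4-yl]propanoic acid
Conditions: t-BuCHO, TsOH (cat.), H2SO4 (cat.), pentane, reflux, Dean–Stark
Reagents that add atoms: pivalaldehyde CC(C)(C)C=O
Why: Acid-catalysed acetalisation of the α-hydroxy acid unit gives the five-membered dioxolanone as the thermodynamically preferred cis isomer (tert-butyl and side chain on one face) and leaves the second carboxyl group free.

**Step 13**
Reactants: 17 dioxolanone acid; 12 (Z)-enal
Product: 19 C8-spiro dioxolanone γ-lactone (2R;5Z;7S;8S;17R; acetal carbon R), via aldol hydroxy acid 18 (not isolated)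
Conditions: LiHMDS (2.1 equiv), THF, −78 °C; 12, −78 °C; AcOH; PPTS (cat.), CH2Cl2, rt
Reagents that add atoms: none
Why: Aldol addition by self-regeneration of stereocentres followed by lactonisation, in which the aldehyde attacks the carboxylate-protected dioxolanone enolate anti to the tert-butyl group (C8, overall retention) through a Zimmerman–Traxler chair whose ring-fixed enolate geometry places O–C7 syn to C17 (C7), and the γ-hydroxy acid then closes the lactone.

**Step 14**
Reactants: 19 spiro dioxolanone lactone
Product: 20 C8,C9-diol lactone with cyclohexa-2,5-dienyl ring (2R;5Z;7S;8R;17R)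
Conditions: NaBH4, THF/EtOH, −20 °C; aq. NH4Cl
Reagents that add atoms: none
Why: Chemoselective borohydride reduction, in which the dioxolanone carbonyl is an α-oxygenated acylal-type ester far more electrophilic than the α-branched γ-lactone or the acetate, and its collapse releases pivalaldehyde and the C8 hydroxyl while C9 is taken down to CH2OH.

**Step 15**
Reactants: 20 diene diol
Product: 21 dienone diol (4-methyl-4-substituted cyclohexa-2,5-dienone; 2R;5Z;7S;8R;17R)
Conditions: Rh2(cap)4 (1 mol %), t-BuOOH (70 % aq.), CH2Cl2, rt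
Reagents that add atoms: tert-butyl hydroperoxide CC(C)(C)OO
Why: Dirhodium caprolactamate/hydroperoxide allylic oxidation, in which the tert-butylperoxyl radical abstracts the weakest, doubly allylic C12–H and the resulting peroxide collapses to the cross-conjugated dienone, whereas carbinol and mono-allylic C–H bonds are stronger.

**Step 16**
Reactants: 21 dienone diol
Product: 22 tricyclic 9-hydroxy enone (1S;2R;5Z;7S;8R;9R;10S;17R)
Conditions: Ir[dF(CF3)ppy]2(dtbbpy)PF6 (2 mol %), quinuclidine (20 mol %), Ph2BOH (20 mol %), MeCN (1 mM), blue LEDs, rt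
Reagents that add atoms: none
Why: Proposed new method: The excited iridium(III) complex oxidises quinuclidine, whose radical cation abstracts a hydridic C9–H from the anionic diphenylborinate chelate of the C8/C9 diol; the nucleophilic α-oxy C9 radical adds to C10, the β-carbon of one enone arm, and the C11 α-keto radical is reduced by iridium(II) and protonated, so that 21 is isomerised to 22 without any stoichiometric reagent. The closest known reaction types are the borinic acid/quinuclidine/photoredox C–H alkylation of 1,2-diols with acrylates and photoredox Giese macrocyclisations; new here are the ten-membered carbocycle and the cyclohexadienone acceptor. The ten-membered ring closes in the 10-exo-trig mode, helped by the (Z)-C5=C6 bond, the trans-disubstituted lactone, the fully substituted C1 and C8 and the borinate ring, which leave few free rotors, and by the early transition state of a radical addition, which tolerates the two neopentyl-type termini better than a polar alternative. C10: attack should come anti to the C1–C2 bond, on the face of the smaller C15 methyl, because the syn mode would force a nearly eclipsed C2–C1–C10–C9 torsion into the medium ring (hence trans fusion); C1: the adjacent C2 stereocentre should select the enone arm whose closure keeps H-2 inside and the acetoxy group outside the forming ring; C9: with C8 anti to C1 about the forming bond, H-9 rather than O-9 has to face the C15 methyl, which puts O-9 over the six-membered ring (9R). The selectivities needed are the site of hydrogen abstraction (only C9–H is α to a borinate oxygen, C2–H and C7–H are deactivated α-acyloxy C–H bonds, and the allylic C–H bonds are not hydridic), ring closure over oligomerisation (high dilution and a low stationary radical concentration) and single addition (C14 of the remaining enone cannot be reached once the ring is closed).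

**Step 17**
Reactants: 22 tricyclic enone
Product: 23 11-methylene cross-conjugated dienone (1S;2R;5Z;7S;8R;9R;10R;17R)
Conditions: (CH2O)n, N-methylanilinium trifluoroacetate, THF, reflux
Reagents that add atoms: formaldehyde (from paraformaldehyde) C=O
Why: Mannich-type α-methylenation (aminomethylation by the formaldehyde-derived iminium ion, then β-elimination of the amine), for which C11 is the only enolisable position because C1 is quaternary, and the weakly acidic medium should spare lactone, acetate and hydroxyl groups.

**Step 18**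
Reactants: 23 methylene dienone
Product: 25 9-acetate 12α-alcohol with C11=CH2 (1S;2R;5Z;7S;8S;9R;10S;12R;17R), via C9 hemiacetal 24 (not isolated)
Conditions: CH3CHO (excess), SmI2 (30 mol %, premixed with CH3CHO), THF, −10 °C
Reagents that add atoms: acetaldehyde CC=O
Why: Proposed new method: the C9 hydroxyl adds to acetaldehyde, samarium(III) binds the hemiacetal alkoxide and the C12 carbonyl, and the hemiacetal hydride is transferred intramolecularly to the β-face of C12 (the face that carries C9, whose oxygen lies above the ring), which gives the 12α-alcohol and turns C9–OH into the C9 acetate in one operation; the closest known reaction type is the Evans–Tishchenko reduction of β-hydroxy ketones and enones, from which this case differs by the 1,4-distance of hydroxyl and ketone, compensated by their rigid proximity.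

**Step 19**
Reactants: 25 exomethylene allylic alcohol
Product: 26 target CNP0222085.1 (1S;2R;5Z;7S;8S;9R;10S;11R;12R;17R)
Conditions: [Rh(nbd)(dppb)]BF4 (5 mol %), H2 (50 bar), CH2Cl2, rt, stopped after 1 equiv H2
Reagents that add atoms: none
Why: Hydroxyl-directed hydrogenation with a cationic rhodium catalyst, in which coordination to the allylic C12–OH delivers H2 to the α-face of the unhindered 1,1-disubstituted C11=CH2, placing H-11 cis and the new methyl trans to the hydroxyl, while the trisubstituted C5=C6 and the neopentyl-flanked C13=C14 should react more slowly.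

**Compound list**
1 | acetophenone | CC(=O)c1ccccc1 | starting material
2 | 1-(1-methylcyclohexa-2,5-dien-1-yl)ethan-1-one | CC(=O)C1(C)C=CCC=C1 | intermediate
3 | (tert-butyldimethylsilyloxy)acetaldehyde | O=CCO[Si](C)(C)C(C)(C)C | starting material
4 | ethyl 2-[bis(2,2,2-trifluoroethoxy)phosphoryl]propanoate | CCOC(=O)C(C)P(=O)(OCC(F)(F)F)OCC(F)(F)F | starting material
5 | ethyl (2Z)-4-[(tert-butyldimethylsilyl)oxy]-2-methylbut-2-enoate | CCOC(=O)/C(C)=C\CO[Si](C)(C)C(C)(C)C | intermediate
6 | (2Z)-4-[(tert-butyldimethylsilyl)oxy]-2-methylbut-2-en-1-ol | OC/C(C)=C\CO[Si](C)(C)C(C)(C)C | intermediate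
7 | {[(2Z)-4-bromo-3-methylbut-2-en-1-yl]oxy}(tert-butyl)dimethylsilane | BrC/C(C)=C\CO[Si](C)(C)C(C)(C)C | intermediate
8 | (4Z)-6-silyloxy-4-methyl-1-(1-methylcyclohexa-2,5-dien-1-yl)hex-4-en-1-one | CC1(C=CCC=C1)C(=O)CC/C(C)=C\CO[Si](C)(C)C(C)(C)C | intermediate
9 | (1R,4Z)-alcohol from 8 (C2 carbinol) | CC1(C=CCC=C1)[C@H](O)CC/C(C)=C\CO[Si](C)(C)C(C)(C)C | intermediate
10 | (1R,4Z)-acetate of 9 | CC1(C=CCC=C1)[C@H](OC(C)=O)CC/C(C)=C\CO[Si](C)(C)C(C)(C)C | intermediate
11 | (1R,4Z)-6-hydroxy-4-methyl-1-(1-methylcyclohexa-2,5-dien-1-yl)hex-4-en-1-yl acetate | CC1(C=CCC=C1)[C@H](OC(C)=O)CC/C(C)=C\CO | intermediate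
12 | (1R,4Z)-4-methyl-1-(1-methylcyclohexa-2,5-dien-1-yl)-6-oxohex-4-en-1-yl acetate | CC1(C=CCC=C1)[C@H](OC(C)=O)CC/C(C)=C\C=O | intermediate
13 | (4R)-4-benzyl-3-propanoyl-1,3-oxazolidin-2-one | CCC(=O)N1[C@H](Cc2ccccc2)COC1=O | starting material
14 | ethyl glyoxylate | CCOC(=O)C=O | starting material
15 | ethyl (2R,3R)-4-[(4R)-4-benzyl-2-oxo-1,3-oxazolidin-3-yl]-2-hydroxy-3-methyl-4-oxobutanoate | O=C([C@H](C)[C@H](C(=O)OCC)O)N1[C@H](Cc2ccccc2)COC1=O | intermediate
16 | (2R,3R)-2-hydroxy-3-methylbutanedioic acid | OC(=O)[C@H](C)[C@H](C(=O)O)O | intermediate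
17 | (2R)-2-[(2R,4R)-2-tert-butyl-5-oxo-1,3-dioxolan-4-yl]propanoic acid | OC(=O)[C@H](C)[C@@H]1C(=O)O[C@H](C(C)(C)C)O1 | intermediate
18 | aldol hydroxy acid: C7 carbinol (S) bonded to C8 (S) of the dioxolanone, free C19 acid, not isolated | CC1(C=CCC=C1)[C@H](OC(C)=O)CC/C(C)=C\[C@H](O)[C@@]1([C@@H](C)C(=O)O)C(=O)O[C@H](C(C)(C)C)O1 | intermediate
19 | γ-lactone (O on C7, C19 carbonyl, 17R-methyl) spiro-fused at C8 to the 2-tert-butyl-dioxolanone (C9 carbonyl); 2R, 5Z, 7S, 8S | CC1(C=CCC=C1)[C@H](OC(C)=O)CC/C(C)=C\[C@@H]1OC(=O)[C@H](C)[C@]1(C2=O)O[C@@H](C(C)(C)C)O2 | intermediate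
20 | 8-hydroxy-8-(hydroxymethyl) γ-lactone carrying the (Z)-alkenyl chain, 2-acetate and 1-methylcyclohexa-2,5-dienyl ring; 2R, 7S, 8R, 17R | CC1(C=CCC=C1)[C@H](OC(C)=O)CC/C(C)=C\[C@@H]1OC(=O)[C@H](C)[C@]1(CO)O | intermediate
21 | as 20 but with a 4-methyl-4-substituted cyclohexa-2,5-dien-1-one ring (C12 ketone) | CC1(C=CC(=O)C=C1)[C@H](OC(C)=O)CC/C(C)=C\[C@@H]1OC(=O)[C@H](C)[C@]1(CO)O | intermediate
22 | 20-nor-briarane enone: 2-acetoxy-8,9-dihydroxy-12-oxo-5Z,13-diene lactone; 1S, 2R, 7S, 8R, 9R, 10S, 17R | O[C@@H]1[C@H]2CC(=O)C=C[C@]2(C)[C@H](OC(C)=O)CC/C(C)=C\[C@@H]2OC(=O)[C@H](C)[C@]21O | intermediate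
23 | 2-acetoxy-8,9-dihydroxy-12-oxobriara-5Z,11(20),13-triene lactone | O[C@@H]1[C@H]2C(=C)C(=O)C=C[C@]2(C)[C@H](OC(C)=O)CC/C(C)=C\[C@@H]2OC(=O)[C@H](C)[C@]21O | intermediate
24 | C9 O-(1-hydroxyethyl) hemiacetal of 23, not isolated | CC(O)O[C@@H]1[C@H]2C(=C)C(=O)C=C[C@]2(C)[C@H](OC(C)=O)CC/C(C)=C\[C@@H]2OC(=O)[C@H](C)[C@]21O | intermediate
25 | 2,9-diacetoxy-8,12α-dihydroxybriara-5Z,11(20),13-triene lactone; 1S, 2R, 7S, 8S, 9R, 10S, 12R, 17R | CC(=O)O[C@@H]1[C@H]2C(=C)[C@H](O)C=C[C@]2(C)[C@H](OC(C)=O)CC/C(C)=C\[C@@H]2OC(=O)[C@H](C)[C@]21O | intermediate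
26 | CNP0222085.1, 2,9-diacetoxy-8,12-dihydroxybriara-5Z,13-diene lactone; 1S, 2R, 7S, 8S, 9R, 10S, 11R, 12R, 17R | CC(=O)O[C@@H]1[C@H]2[C@@H](C)[C@H](O)C=C[C@]2(C)[C@H](OC(C)=O)CC/C(C)=C\[C@@H]2OC(=O)[C@H](C)[C@]21O | target

**Step count**
- Total steps: 19.
- Longest linear sequence: 15 steps (3 → 5 → 6 → 7 → 8 → 9 → 10 → 11 → 12 → 19 → 20 → 21 → 22 → 23 → 25 → 26).

**Steps most likely to fail**

1. **Step 16.**
   - What may go wrong: closure of the ten-membered ring between two crowded termini may be slower than quenching, oxidation or intermolecular addition of the C9 radical. The two enone arms may be poorly discriminated. The β-hydroxy radical may lose the C8 oxygen by spin-centre shift.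
   - Fallback: it sets out from 21. The primary carbinol is oxidised selectively (TEMPO, PhI(OAc)2, CH2Cl2) to the α-hydroxy aldehyde F1. The same bond is then closed as a samarium ketyl–enone reductive cyclisation (SmI2, t-BuOH, THF, slow addition at high dilution). Here the C8/C9 oxygens are held in a samarium(III) chelate and the samarium enolate is protonated. This returns to the route at 22.

2. **Step 18.**
   - What may go wrong: hydride transfer through the enlarged cyclic transition state may be too slow. Tishchenko dimerisation of acetaldehyde, acetalisation of the C8/C9 diol, or isomerisation of the exocyclic olefin could then take over.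

3. **Step 14.**
   - What may go wrong: the γ-lactone may be over-reduced. The lactone acyl group may migrate from O–C7 to the new primary C9 hydroxyl in the basic borate medium.
   - Fallback: it sets out from 19. Thiolysis of the acylal-type dioxolanone (EtSH, Et3N cat., CH2Cl2) is irreversible because pivalaldehyde is expelled, whereas opening of the γ-lactone is reversible, and it gives the α-hydroxy thioester F2. Fukuyama reduction (Et3SiH, Pd/C, acetone) gives the α-hydroxy aldehyde F3. Brief treatment with NaBH4 at −78 °C, where no ester reacts, returns to the route at 20.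

**Further compounds**
F1 | step 16 | C9 α-hydroxy aldehyde of dienone 21 | CC1(C=CC(=O)C=C1)[C@H](OC(C)=O)CC/C(C)=C\[C@@H]1OC(=O)[C@H](C)[C@]1(C=O)O
F2 | step 14 | C9 S-ethyl thioester of the 8-hydroxy lactone | CC1(C=CCC=C1)[C@H](OC(C)=O)CC/C(C)=C\[C@@H]1OC(=O)[C@H](C)[C@]1(C(=O)SCC)O
F3 | step 14 | C9 α-hydroxy aldehyde of the diene series | CC1(C=CCC=C1)[C@H](OC(C)=O)CC/C(C)=C\[C@@H]1OC(=O)[C@H](C)[C@]1(C=O)O
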